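Locants follow neolignan usage: C7 is the benzylic carbinol carbon, C8 the aryloxy methine and C9 the acetoxymethyl carbon.

## The problem

Compound 11 is an open-chain 8-O-4′ neolignan. A three-carbon chain (C7–C8–C9) carries the 3,4,5-trimethoxyphenyl ring on C7, the oxygen of a 4-allyl-2,6-dimethoxyphenol on C8 and an acetate on O9. No ring has to be closed, and the skeleton comes down to two bonds, C7–C8 and C8–OAr. The SMILES string reads as 7R,8R, the threo series, which is syn when C9–C8–C7–aryl is drawn as a zigzag.

The two stereocentres are neighbours, but neither controls the other dependably. Chelate and Felkin–Anh models predict opposite results for an α-aryloxy carbonyl group, and an ether oxygen flanked by two methoxy groups is a poor ligand, so control from outside the substrate is preferred. The phenol is blocked at both ortho positions, which argues for making the C8–O bond at an unhindered CH2 carbon and not by displacement at a finished stereocentre.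

Three groups limit the reagents:
- The allyl group is moved into conjugation by strong base or by metal hydrides with a free site, and it is attacked by boranes and by H2/metal.
- The electron-rich benzylic carbinol at C7 is ionised by strong acid.
- The primary acetate is cleaved by hydrides and organometallics and can migrate to O7 under base.

The feature that opens the shortest way is the 1,3-relationship of O7 and O9. With C7 as a ketone and C9 as an ester, the C8–H bond lies between two carbonyl groups and next to the aryloxy oxygen, so C8 racemises through the enol. One hydride transfer to C7 that selects one face and one C8 epimer then fixes both centres.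

## Retrosynthesis

**11 ⇒ 10.** The acetyl–O9 bond is cut first. The acetate survives neither the hydride that creates the C9 carbinol nor any enolate chemistry, so it has to come last. Carrying it earlier, or separating O7 from O9 with protecting groups, would add two or three steps. Diol 10 is simpler by only one acyl group, but its two hydroxyl groups differ clearly: O9 is primary, while O7 is secondary, benzylic and shielded by the neighbouring 2,6-dimethoxyaryloxy group. The forward reaction must monoacylate O9 and must not allow migration to O7.

**10 ⇒ 9.** No skeletal bond is cut here; C9 is raised from carbinol to ethyl ester. This change acidifies C8–H for the next retrosynthetic step and gives C8 enolate character for the C7–C8 bond. An amide, nitrile or aldehyde at C9 would serve the same purpose, but the ester is the cheapest and comes ready-made in 2. The forward reaction is a hydride reduction that leaves the allyl group alone and consumes the ester before the C7 alkoxide can undergo retro-aldol cleavage or C8 can epimerise.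

**9 ⇒ 7.** The C7–H bond is cut, and both stereocentres disappear at once. C7 becomes trigonal and C8 becomes configurationally mobile through enol 8.
- The neighbouring cuts are less attractive. A stereocontrolled C7–C8 aldol needs a stoichiometric auxiliary, and a stereospecific C8–O displacement needs a doubly ortho-blocked phenoxide to attack a secondary carbon.
- Ketoester 7 carries no stereochemical information, so it can be assembled by any convenient racemic chemistry.
- The forward reaction has to meet four demands: racemisation faster than reduction, one carbonyl face, one C8 epimer (the one leading to syn), and C=O reduction without any reaction at the allyl C=C.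

**7 ⇒ 3 + 4.** The C7–C8 bond is cut in a crossed Claisen sense, which splits the molecule into two halves of similar size.
- Acid chloride 4 cannot enolise, so only ester 3 can supply the nucleophile, lithium enolate 5. The product is protected in the flask as its own enolate 6.
- The neighbouring cut, C8–O (phenoxide 1 on an α-bromo ketoester), would pair an electron-rich, hindered phenoxide with a halide prone to attack at bromine.
- The forward reaction needs C- rather than O-acylation and a base too weak to remove the allylic–benzylic protons of the allyl arene.

**3 ⇒ 1 + 2.** The O–C8 bond is cut while C8 is still a CH2 group. The unhindered, activated primary bromide 2 makes up for the steric demand of phenol 1. Both compounds are commercial, as is 4.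

## Roads not taken

**Alternative 1:** The cut removes C8–H and C9–O and leads back to an enol ether.
- **Route:** A1 is the 4-bromo-2,6-dimethoxyphenyl ester of O-silylated (R)-3,4,5-trimethoxymandelic acid. Methylenation (Tebbe or Petasis reagent) would convert it into enol ether A2. Rhodium-catalysed catecholborane addition and oxidation would then give threo alcohol A3.
- **Merits:** The C8–O bond arises from an esterification. C7 comes from a mandelate of secure configuration. No intermediate has an epimerisable centre.
- **Weak points:**
  - Catalysed hydroboration of 1,1-disubstituted allylic silyl ethers is known to favour syn, but those cases carry an alkyl group where A2 carries an aryloxy group, so the diastereoselectivity would have to be extrapolated.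
  - Boron at C9 sits β to an aryloxide leaving group on C8, and fragmentation of this β-oxygenated borane to an alkene is a real threat.
  - The allyl group cannot be present during hydroboration. A bromide placeholder and a late palladium-catalysed allylation are needed, besides acetylation and desilylation.
  - The enantiopure mandelic acid needs an asymmetric step of its own.
- **Comparison:** This road would be roughly twice as long as the chosen one, and it sets one centre at a time. It is superior only in that it avoids a base-labile stereocentre. The chosen plan answers this by removing the C8 acidity one step after the centre is set.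

**Alternative 2:** The cut is C7–C8, made with stereocontrol.
- **Route:** Imide A4 is the N-(aryloxyacetyl) derivative of (S)-4-benzyl-2-oxazolidinone A5. It would be enolised with dibutylboron triflate and a tertiary amine and added to 3,4,5-trimethoxybenzaldehyde A6. The Evans syn aldol gives imide A7 through a closed chair transition state. Mapping the known outcome of the S auxiliary onto this glycolate gives 2S,3R, the geometry of 11. Reductive removal of the auxiliary gives diol 10 directly.
- **Merits:** A skeletal bond and both centres form in one step, and the sense of induction is highly predictable. In stereochemical reliability this road is better than the chosen one.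
- **Weak points:** It uses a stoichiometric auxiliary and boron triflate. Two extra operations (saponification of 3, N-acylation) are needed to mount the auxiliary. There is an oxidative boron work-up, and a borohydride cleavage takes place in the presence of a terminal alkene.
- **Comparison:** The chosen plan sets against this a chirality source used in catalytic amount, one step fewer, access to either enantiomer by exchanging the catalyst, and a racemic precursor made from an acid chloride. Both roads pass through 3 and 10, so the aldol remains available as the fallback.

**Alternative 3:** The cut is the C7–aryl bond.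
- **Route:** Prochiral 2-(4-allyl-2,6-dimethoxyphenoxy)propane-1,3-diol A8 would be desymmetrised by lipase monoacylation. Silylation, deacylation and oxidation would convert it into (R)-aldehyde A9. 3,4,5-Trimethoxyphenylmagnesium bromide A10 would then add under chelation control to give threo silyl ether A11.
- **Merits:** The endgame is convergent, and the desymmetrisation can in principle convert all the material into one enantiomer.
- **Weak points:**
  - Threo selectivity needs a Cram chelate through the C8 ether oxygen, which is weakly basic and crowded. The Felkin–Anh pathway leads to the erythro isomer, and the ortho-methoxy groups offer competing binding sites.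
  - A9 is an α-aryloxy aldehyde with a β-silyloxy group. In the presence of a basic Grignard reagent, enolisation, racemisation and β-elimination are all plausible.
  - The O7/O9 differentiation in A11 brings no advantage. Placing the acetate still means desilylation to 10 followed by the same selective acetylation.
- **Comparison:** About nine steps would be needed, and the centres are set one after the other, the second with doubtful control. This road is better only in avoiding a metal hydride next to the allyl group. The chosen plan relies on the coordinative saturation of its hydride on that point.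

Key step: step 3

Assumption: the sense of induction of the (S,S) catalyst is carried over from simple aryl ketones and should be checked on 9 by Mosher ester analysis; if it proves opposite, the (R,R) catalyst takes its place with nothing else changed.

## Route

Step 1
Reactants: 1 4-allyl-2,6-dimethoxyphenol; 2 ethyl bromoacetate
Product: 3 ethyl 2-(4-allyl-2,6-dimethoxyphenoxy)acetate
Conditions: K2CO3, acetone, reflux
Reagents that add atoms: none
Why: Williamson ether synthesis; the activated, unhindered primary bromide accepts even a phenoxide blocked at both ortho positions, and carbonate is too weak to move the allyl double bond.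

Step 2
Reactants: 3 ethyl 2-(4-allyl-2,6-dimethoxyphenoxy)acetate; 4 3,4,5-trimethoxybenzoyl chloride
Product: 7 racemic ethyl 2-(4-allyl-2,6-dimethoxyphenoxy)-3-oxo-3-(3,4,5-trimethoxyphenyl)propanoate, via lithium ester enolate 5 (not isolated), via lithium ketoester enolate 6 (not isolated)
Conditions: LiHMDS (2.1 equiv), THF, −78 °C; 4 (1.0 equiv), −78 to −20 °C; AcOH quench
Reagents that add atoms: none
Why: Crossed Claisen condensation (C-acylation of an ester enolate by a non-enolisable aroyl chloride); the second equivalent of base stores the more acidic product as enolate 6 and so prevents proton exchange with 5, and LiHMDS is too weak to deprotonate the allyl arene. The C8 centre forms racemic, which is what step 3 requires.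

Step 3
Reactants: 7 racemic ethyl 2-(4-allyl-2,6-dimethoxyphenoxy)-3-oxo-3-(3,4,5-trimethoxyphenyl)propanoate
Product: 9 ethyl (2S,3R)-2-(4-allyl-2,6-dimethoxyphenoxy)-3-hydroxy-3-(3,4,5-trimethoxyphenyl)propanoate (syn), via enol tautomer 8 (not isolated)
Conditions: RuCl[(S,S)-TsDPEN](p-cymene) (1 mol %), HCO2H/Et3N (5:2), CH2Cl2, 30 °C
Reagents that add atoms: none
Why: This is a Noyori–Ikariya asymmetric transfer hydrogenation run as a dynamic kinetic resolution, the reaction type known for α-alkoxy β-keto esters, which give syn α-alkoxy β-hydroxy esters. Formate turns the 16-electron ruthenium amide into the 18-electron Ru–H/N–H species with loss of CO2, and this species passes hydride to C7 and a proton to the carbonyl oxygen through an outer-sphere six-membered transition state; no ring closes. The enantiomers of 7 interconvert through enol 8 in the amine-buffered medium, and the slow reduction expected for a hindered, electron-rich aryl ketone helps racemisation stay ahead of hydride transfer. C7 is set by the catalyst: the CH/π contact between the η6-arene and the trimethoxyphenyl ring orients the ketone as in acetophenone, which the (S,S) catalyst reduces to the S alcohol, and the same spatial sense (Si face here) is 7R, that is 3R in 9, because C8 outranks the aryl carbon. C8 is set by matching: the fast-reacting epimer is the one for which the catalyst's face is also the polar Felkin–Anh face, with the C8–OAr bond anti to the incoming hydride, the ester beside the carbonyl oxygen and C8–H beside the aryl ring, and this arrangement leads to the syn 2S,3R ester. The step needs face selectivity, epimer selectivity and chemoselectivity for C=O over the allyl C=C; the bulky aryloxy group sharpens the difference between the epimers, and the coordinatively saturated hydride has no site for alkene binding, insertion or isomerisation.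

Step 4
Reactants: 9 ethyl (2S,3R)-2-(4-allyl-2,6-dimethoxyphenoxy)-3-hydroxy-3-(3,4,5-trimethoxyphenyl)propanoate
Product: 10 (1R,2R)-2-(4-allyl-2,6-dimethoxyphenoxy)-1-(3,4,5-trimethoxyphenyl)propane-1,3-diol
Conditions: LiAlH4, THF, 0 °C; H2O/aq NaOH work-up
Reagents that add atoms: none
Why: Hydride reduction of an unprotected β-hydroxy α-aryloxy ester to the 1,3-diol, a standard operation in arylglycerol β-aryl ether chemistry; isolated alkenes are inert to LiAlH4 and fast reduction at 0 °C should outrun retro-aldol cleavage. No bond to C7 or C8 is touched (the C8 descriptor changes from S to R only through CIP ranking), and C8 is no longer acidic afterwards.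

Step 5
Reactants: 10 (1R,2R)-2-(4-allyl-2,6-dimethoxyphenoxy)-1-(3,4,5-trimethoxyphenyl)propane-1,3-diol
Product: 11 (2R,3R)-2-(4-allyl-2,6-dimethoxyphenoxy)-3-hydroxy-3-(3,4,5-trimethoxyphenyl)propyl acetate (target)
Conditions: AcCl (1.05 equiv), 2,4,6-collidine, CH2Cl2, −78 °C
Reagents that add atoms: acetyl chloride, CC(=O)Cl
Why: Kinetically selective acetylation of a primary alcohol beside a secondary one with acetyl chloride and a hindered pyridine base at low temperature; O7 is secondary, benzylic and screened by the 2,6-dimethoxyaryloxy group. The weak, non-nucleophilic base should not promote O9→O7 acyl migration, and no stereocentre is affected.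

## Compound list

1 | 4-allyl-2,6-dimethoxyphenol | C=CCc1cc(OC)c(O)c(OC)c1 | starting material
2 | ethyl bromoacetate | CCOC(=O)CBr | starting material
3 | ethyl 2-(4-allyl-2,6-dimethoxyphenoxy)acetate | C=CCc1cc(OC)c(OCC(=O)OCC)c(OC)c1 | intermediate
4 | 3,4,5-trimethoxybenzoyl chloride | COc1cc(C(=O)Cl)cc(OC)c1OC | starting material
5 | lithium enolate of 3 (geometry without consequence) | C=CCc1cc(OC)c(OC=C([O-])OCC)c(OC)c1.[Li+] | intermediate
6 | lithium enolate of 7 (chelated form, O− cis to the ester) | C=CCc1cc(OC)c(O/C(C(=O)OCC)=C(/[O-])c2cc(OC)c(OC)c(OC)c2)c(OC)c1.[Li+] | intermediate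
7 | racemic ethyl 2-(4-allyl-2,6-dimethoxyphenoxy)-3-oxo-3-(3,4,5-trimethoxyphenyl)propanoate | C=CCc1cc(OC)c(OC(C(=O)OCC)C(=O)c2cc(OC)c(OC)c(OC)c2)c(OC)c1 | intermediate
8 | ethyl (E)-2-(4-allyl-2,6-dimethoxyphenoxy)-3-hydroxy-3-(3,4,5-trimethoxyphenyl)acrylate (hydrogen-bonded enol of 7, OH cis to the ester) | C=CCc1cc(OC)c(O/C(C(=O)OCC)=C(/O)c2cc(OC)c(OC)c(OC)c2)c(OC)c1 | intermediate
9 | ethyl (2S,3R)-2-(4-allyl-2,6-dimethoxyphenoxy)-3-hydroxy-3-(3,4,5-trimethoxyphenyl)propanoate | C=CCc1cc(OC)c(O[C@H](C(=O)OCC)[C@H](O)c2cc(OC)c(OC)c(OC)c2)c(OC)c1 | intermediate
10 | (1R,2R)-2-(4-allyl-2,6-dimethoxyphenoxy)-1-(3,4,5-trimethoxyphenyl)propane-1,3-diol | C=CCc1cc(OC)c(O[C@H](CO)[C@H](O)c2cc(OC)c(OC)c(OC)c2)c(OC)c1 | intermediate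
11 | (2R,3R)-2-(4-allyl-2,6-dimethoxyphenoxy)-3-hydroxy-3-(3,4,5-trimethoxyphenyl)propyl acetate | C=CCc1cc(OC)c(O[C@H](COC(C)=O)[C@H](O)c2cc(OC)c(OC)c(OC)c2)c(OC)c1 | target

## Step count and risks

Total step count: 5. Longest linear sequence: 5 steps (1 → 3 → 7 → 9 → 10 → 11).

**Step 3 (key step).**
- **What may go wrong:**
  - The most likely failure is incomplete epimer selection. The aryloxy group is much larger than the alkoxy groups for which the method is known. It may slow enolisation to the crowded enol 8 so that racemisation falls behind reduction, or it may let the catalyst accept both C8 epimers. Either would let anti isomer through.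
  - Migration of the allyl double bond into conjugation could occur if the catalyst decays to unsaturated ruthenium hydrides.
  - The absolute sense of induction rests on analogy.
- **Adjustments within the plan:** An amine-richer formic acid/triethylamine mixture would speed racemisation. The sulfonyl group and η6-arene can be varied, and a tethered catalyst can be used.
- **Fallback (from 3, back at 10):** The centres are set by an auxiliary instead of a catalyst. Ester 3 is saponified to 2-(4-allyl-2,6-dimethoxyphenoxy)acetic acid F1. The acid is activated as 2-(4-allyl-2,6-dimethoxyphenoxy)acetic pivalic anhydride F2, which acylates lithiated A5 to give imide A4. Boron enolisation and addition to aldehyde A6 give syn aldol imide A7. Lithium borohydride removes the auxiliary reductively and gives diol 10.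

**Step 2.**
- **What may go wrong:** The product enolate may be O-acylated by remaining acid chloride. The amide base may consume the acid chloride, and 3 may self-condense, because three nucleophiles compete for one electrophile.
- **Fallback (from 3 through enolate 5, back at 7):** The electrophile and the oxidation level are changed. Enolate 5 adds to aldehyde A6 in a plain aldol reaction to give ethyl 2-(4-allyl-2,6-dimethoxyphenoxy)-3-hydroxy-3-(3,4,5-trimethoxyphenyl)propanoate as a racemic syn/anti mixture F3. Dess–Martin oxidation of the benzylic carbinol then gives 7. The stereochemistry of the aldol is irrelevant because it is erased.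

**Step 4.**
- **What may go wrong:** Retro-aldol cleavage or C8 epimerisation may occur through the metal alkoxide at O7 before the ester is consumed, since 9 is a β-hydroxy ester with an acidified α-position.
- **Fallback (from 9, back at 11):** O7 is masked so that no alkoxide can form.
  - TBSOTf/2,6-lutidine gives ethyl (2S,3R)-2-(4-allyl-2,6-dimethoxyphenoxy)-3-(tert-butyldimethylsilyloxy)-3-(3,4,5-trimethoxyphenyl)propanoate F4.
  - DIBAL-H gives (2R,3R)-2-(4-allyl-2,6-dimethoxyphenoxy)-3-(tert-butyldimethylsilyloxy)-3-(3,4,5-trimethoxyphenyl)propan-1-ol F5.
  - Ac2O/pyridine gives (2R,3R)-2-(4-allyl-2,6-dimethoxyphenoxy)-3-(tert-butyldimethylsilyloxy)-3-(3,4,5-trimethoxyphenyl)propyl acetate F6.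
  - HF·pyridine frees O7 without base and gives 11.
  - This bypasses 10 and the selectivity question of step 5, at the price of two more steps.

**Step 5.**
- **What may go wrong:** Over-acetylation at O7, and acyl migration from O9 to O7 during work-up, since the two oxygens can reach each other through a six-membered transition state.
- **Fallback (from 10, back at 11):** Regiocontrol is handed to an enzyme. A lipase-catalysed transesterification with vinyl acetate in an organic solvent at neutral pH is used. The active site admits the primary hydroxyl but not the crowded benzylic one, and no base is present to drive migration.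

## Further compounds

F1 | step 3 | 2-(4-allyl-2,6-dimethoxyphenoxy)acetic acid | C=CCc1cc(OC)c(OCC(=O)O)c(OC)c1
F2 | step 3 | 2-(4-allyl-2,6-dimethoxyphenoxy)acetic pivalic anhydride | C=CCc1cc(OC)c(OCC(=O)OC(=O)C(C)(C)C)c(OC)c1
F3 | step 2 | ethyl 2-(4-allyl-2,6-dimethoxyphenoxy)-3-hydroxy-3-(3,4,5-trimethoxyphenyl)propanoate, racemic syn/anti mixture | C=CCc1cc(OC)c(OC(C(=O)OCC)C(O)c2cc(OC)c(OC)c(OC)c2)c(OC)c1
F4 | step 4 | ethyl (2S,3R)-2-(4-allyl-2,6-dimethoxyphenoxy)-3-(tert-butyldimethylsilyloxy)-3-(3,4,5-trimethoxyphenyl)propanoate | C=CCc1cc(OC)c(O[C@H](C(=O)OCC)[C@H](O[Si](C)(C)C(C)(C)C)c2cc(OC)c(OC)c(OC)c2)c(OC)c1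
F5 | step 4 | (2R,3R)-2-(4-allyl-2,6-dimethoxyphenoxy)-3-(tert-butyldimethylsilyloxy)-3-(3,4,5-trimethoxyphenyl)propan-1-ol | C=CCc1cc(OC)c(O[C@H](CO)[C@H](O[Si](C)(C)C(C)(C)C)c2cc(OC)c(OC)c(OC)c2)c(OC)c1
F6 | step 4 | (2R,3R)-2-(4-allyl-2,6-dimethoxyphenoxy)-3-(tert-butyldimethylsilyloxy)-3-(3,4,5-trimethoxyphenyl)propyl acetate | C=CCc1cc(OC)c(O[C@H](COC(C)=O)[C@H](O[Si](C)(C)C(C)(C)C)c2cc(OC)c(OC)c(OC)c2)c(OC)c1
F0 | step 5 | none | none
A1 | alternative 1 | 4-bromo-2,6-dimethoxyphenyl (R)-2-(tert-butyldimethylsilyloxy)-2-(3,4,5-trimethoxyphenyl)acetate | COc1cc(Br)cc(OC)c1OC(=O)[C@H](O[Si](C)(C)C(C)(C)C)c2cc(OC)c(OC)c(OC)c2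
A2 | alternative 1 | (R)-[2-(4-bromo-2,6-dimethoxyphenoxy)-1-(3,4,5-trimethoxyphenyl)allyloxy](tert-butyl)dimethylsilane | COc1cc(Br)cc(OC)c1OC(=C)[C@H](O[Si](C)(C)C(C)(C)C)c2cc(OC)c(OC)c(OC)c2
A3 | alternative 1 | (2R,3R)-2-(4-bromo-2,6-dimethoxyphenoxy)-3-(tert-butyldimethylsilyloxy)-3-(3,4,5-trimethoxyphenyl)propan-1-ol | COc1cc(Br)cc(OC)c1O[C@H](CO)[C@H](O[Si](C)(C)C(C)(C)C)c2cc(OC)c(OC)c(OC)c2
A4 | alternative 2 | (S)-3-[2-(4-allyl-2,6-dimethoxyphenoxy)acetyl]-4-benzyloxazolidin-2-one | C=CCc1cc(OC)c(OCC(=O)N2C(=O)OC[C@@H]2Cc3ccccc3)c(OC)c1
A5 | alternative 2 | (S)-4-benzyl-2-oxazolidinone | O=C1N[C@@H](Cc2ccccc2)CO1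
A6 | alternative 2 | 3,4,5-trimethoxybenzaldehyde | COc1cc(C=O)cc(OC)c1OC
A7 | alternative 2 | (S)-3-[(2S,3R)-2-(4-allyl-2,6-dimethoxyphenoxy)-3-hydroxy-3-(3,4,5-trimethoxyphenyl)propanoyl]-4-benzyloxazolidin-2-one | C=CCc1cc(OC)c(O[C@H](C(=O)N2C(=O)OC[C@@H]2Cc3ccccc3)[C@H](O)c4cc(OC)c(OC)c(OC)c4)c(OC)c1
A8 | alternative 3 | 2-(4-allyl-2,6-dimethoxyphenoxy)propane-1,3-diol | C=CCc1cc(OC)c(OC(CO)CO)c(OC)c1
A9 | alternative 3 | (R)-2-(4-allyl-2,6-dimethoxyphenoxy)-3-(tert-butyldimethylsilyloxy)propanal | C=CCc1cc(OC)c(O[C@H](CO[Si](C)(C)C(C)(C)C)C=O)c(OC)c1
A10 | alternative 3 | 3,4,5-trimethoxyphenylmagnesium bromide | COc1cc([Mg]Br)cc(OC)c1OC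
A11 | alternative 3 | (1R,2R)-2-(4-allyl-2,6-dimethoxyphenoxy)-3-(tert-butyldimethylsilyloxy)-1-(3,4,5-trimethoxyphenyl)propan-1-ol | C=CCc1cc(OC)c(O[C@H](CO[Si](C)(C)C(C)(C)C)[C@H](O)c2cc(OC)c(OC)c(OC)c2)c(OC)c1
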